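The earlier runs and the new flask come from a simulation from invented constants, and the scatter is random.

The constant I read first is the feed of solid substrate into solution, from the first zeta reading.

all flasks: solid substrate 0.050 M
- zeta: partner 0.14 M; second reagent 0.10 M; run made earlier
- epsilon: partner 0.22 M; second reagent 0.10 M; run made earlier
- delta: partner 0.10 M; second reagent 0.15 M; run made earlier
- flask: partner 0.100 M; second reagent 0.100 M; time 6.0 d

| run | time / d | target / % | starting material / % |
|---|---|---|---|
| zeta | 0.417 | 0 | 8.1 |
| zeta | 1.25 | 4.0 | 13.4 |
| zeta | 2.00 | 5.6 | 15.2 |
| zeta | 3.00 | 15.7 | 16.4 |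
| zeta | 5.00 | 29.9 | 17.2 |
| epsilon | 0.417 | 0 | 6.1 |
| epsilon | 1.25 | 2.4 | 10.3 |
| epsilon | 2.00 | 7.5 | 11.1 |
| epsilon | 3.00 | 18.2 | 12.6 |
| epsilon | 5.00 | 40.4 | 4.8 |
| delta | 1.04 | 2.4 | 13.6 |
| delta | 2.08 | 7.2 | 15.8 |
| delta | 3.00 | 13.0 | 18.3 |
| delta | 4.00 | 21.0 | 18.7 |
| delta | 5.00 | 31.3 | 17.6 |

(readings scatter by 1 percentage point)

- solid, in amounts per volume of the solution: solid substrate
- what may be going on: starting material + partner -> intermediate; second reagent + intermediate -> target; starting material + second reagent -> side product; solid substrate <-> starting material
- at the start none of the solid substrate is in solution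
- starting material means what is dissolved; the solid is not counted in it

- amount of target at 6.0 d, in percent of the solid substrate charged
- concentration of starting material in solution at 6.0 d, in percent of saturation

In zeta, 8.1 % of the charge is dissolved at 0.417 d. Dissolved starting material in zeta then stays between 15.2 % and 17.2 % from 2.00 d to 5.00 d, while the solid shrinks. So I take dissolving as zero order in the solid: a steady feed, whatever solid is left. The whole charge over that feed is the solid lifetime, 5.15 d. This flask has the same solid charge as zeta, and 5.15 d is shorter than its 6.0 d. So I expect the feed in this flask to end before the reading, with starting material already below its plateau.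

The forecast gives 30 % of target and 17 % of saturation, with “The flask should run out near 5.2 d”. The flask gives 35.1 % of target and 26.7 % of saturation.

    starting material + partner → intermediate (k = 0.00515 M⁻¹ min⁻¹)
    second reagent + intermediate → target (k = 0.00312 M⁻¹ min⁻¹)
    starting material + second reagent → side product (k = 0.00219 M⁻¹ min⁻¹)
    solid substrate ⇌ starting material, rate k4*(cs4 - [starting material]) while solid is left; crystals form when [starting material] > cs4 (solubility = 24.0 mM, k = 4.06 × 10⁻⁴ min⁻¹)

In the flask, solid substrate stands at 40.4 % at 3.00 d and 0 % at 6.00 d, while starting material falls from 18.1 % to 12.8 %. A neighbour flask holds a quarter of this flask's solid substrate, with the other charges and the time held. At the same feed its lifetime is 1.34 d, shorter than 6.0 d. At 6.00 d, that neighbour flask holds 0 % of solid substrate, 0.508 % of starting material and 57.4 % of target.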